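**Plan**

1. Retrosynthesis: cut the two interflavan bonds C4–C8 (upper→middle, middle→lower) to give two C4-electrophilic, protected gallocatechin units and one protected catechin unit. In the catechin unit, cut the aryl ether bond O1–C8a of ring C, then C4–C4a.
2. Forward, lower unit: ring A enters as a 3,5-bis(benzyloxy)fluoroarene (fluorine on the future C8a) and is joined through C4 to an erythro epoxy alcohol that carries ring B, C2 and C3. Ring C is then closed by the C2 alkoxide displacing fluoride at C8a.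
3. Enabling feature: in ring A the other two oxygens (O5, O7) are meta to C8a, so they cannot donate into C8a and the charge of the σ-complex falls on C4a, C6 and C8. This electron-rich ring therefore still accepts an alkoxide at C8a, and the closure breaks no bond at C2 or C3.
4. Forward, chain: the C4 cation of acetylated, benzylated gallocatechin alkylates C8 of the catechin unit. A second copy of the same electrophile, brominated at its own C8 so that it cannot alkylate itself, alkylates C8 of the dimer. Deacetylation and hydrogenolysis, which also removes the bromine, finish.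
5. Stereochemistry: lower-unit C2/C3 from a Sharpless kinetic resolution (erythro epoxy alcohol = anti diol, carried with retention into the 2,3-trans ring). Upper- and middle-unit C2/C3 from (+)-gallocatechin. Both C4 centres (4α, 3,4-trans) from attack anti to the 3-acetoxy group that bridges the cation on the β face.

Key step: step 9

Remark: (+)-gallocatechin, the (2R,3S) flavan-3-ol, is taken as purchasable; the catechin unit is built from achiral materials.

**Route**

Step 1
Reactants: 1 1,3,5-trifluorobenzene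
Product: 2 1,3-bis(benzyloxy)-5-fluorobenzene
Conditions: BnOH (2.1 equiv), NaH, NMP, 0 → 80 °C
Reagents that add atoms: benzyl alcohol OCc1ccccc1
Why: Twofold SNAr (addition–elimination) by benzyloxide should stop at the bis-ether, because each alkoxy group introduced lowers the reactivity of the remaining C–F bonds, so the third fluoride is kept as the leaving group of the key step.

Step 2
Reactants: 2 1,3-bis(benzyloxy)-5-fluorobenzene
Product: 3 1,5-bis(benzyloxy)-2-bromo-3-fluorobenzene
Conditions: NBS (1.0 equiv), MeCN, 0 °C, dark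
Reagents that add atoms: N-bromosuccinimide O=C1CCC(=O)N1Br
Why: Electrophilic aromatic bromination is expected para to one benzyloxy group and ortho to the other, at the position flanked by F and OBn, because the site between the two benzyloxy groups is doubly ortho and more hindered.

Step 3
Reactants: 4 3,4-bis(benzyloxy)benzaldehyde
Product: 5 rac-1-[3,4-bis(benzyloxy)phenyl]prop-2-en-1-ol
Conditions: CH2=CHMgBr, THF, −78 → 0 °C; then H2O/NH4Cl
Reagents that add atoms: vinylmagnesium bromide C=C[Mg]Br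
Why: Grignard 1,2-addition to the aldehyde gives the racemic aryl vinyl carbinol needed for the resolution.

Step 4
Reactants: 5 rac-1-[3,4-bis(benzyloxy)phenyl]prop-2-en-1-ol
Product: 6 (R)-[3,4-bis(benzyloxy)phenyl][(2S)-oxiran-2-yl]methanol (erythro epoxy alcohol)
Conditions: Ti(OiPr)4 (0.1 equiv), D-(−)-DIPT (0.15 equiv), t-BuOOH (0.55 equiv), 4 Å MS, CH2Cl2, −20 °C
Reagents that add atoms: tert-butyl hydroperoxide CC(C)(C)OO
Why: Sharpless kinetic resolution by asymmetric epoxidation, in which the Ti(OiPr)4/D-(−)-DIPT catalyst should epoxidise the (S)-alcohol fast on the alkene face that keeps the aryl group away from the catalyst, giving the erythro (anti) epoxy alcohol that fixes both future centres C2 and C3 of the catechin unit while the (R)-alcohol is left behind.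

Step 5
Reactants: 6 (R)-[3,4-bis(benzyloxy)phenyl][(2S)-oxiran-2-yl]methanol
Product: 7 {(R)-[3,4-bis(benzyloxy)phenyl][(2S)-oxiran-2-yl]methoxy}tri(propan-2-yl)silane
Conditions: TIPSOTf, 2,6-lutidine, CH2Cl2, −78 → 0 °C
Reagents that add atoms: triisopropylsilyl trifluoromethanesulfonate CC(C)[Si](C(C)C)(C(C)C)OS(=O)(=O)C(F)(F)F
Why: Silylation of the benzylic hydroxyl under a hindered base leaves the epoxide intact, and the bulky triisopropylsilyl group is chosen because it should not migrate to the neighbouring oxygen under the basic conditions of step 7.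

Step 6
Reactants: 3 1,5-bis(benzyloxy)-2-bromo-3-fluorobenzene; 7 {(R)-[3,4-bis(benzyloxy)phenyl][(2S)-oxiran-2-yl]methoxy}tri(propan-2-yl)silane
Product: 9 (1R,2S)-3-[2,4-bis(benzyloxy)-6-fluorophenyl]-1-[3,4-bis(benzyloxy)phenyl]-1-[(triisopropylsilyl)oxy]propan-2-ol, via [2,4-bis(benzyloxy)-6-fluorophenyl]lithium 8 (not isolated)
Conditions: 3, n-BuLi, THF, −78 °C; then 7, BF3·OEt2, −78 °C; then H2O
Reagents that add atoms: none
Why: Bromine–lithium exchange gives the ortho-fluoroaryllithium, which at −78 °C should not lose LiF, and this opens the BF3-activated terminal epoxide at its CH2 carbon by SN2, forming the C4–C4a bond without touching either stereocentre.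

Step 7
Reactants: 9 (1R,2S)-3-[2,4-bis(benzyloxy)-6-fluorophenyl]-1-[3,4-bis(benzyloxy)phenyl]-1-[(triisopropylsilyl)oxy]propan-2-ol
Product: 11 {(1R,2S)-2-(benzyloxy)-3-[2,4-bis(benzyloxy)-6-fluorophenyl]-1-[3,4-bis(benzyloxy)phenyl]propoxy}tri(propan-2-yl)silane, via sodium alkoxide 10 (not isolated)
Conditions: NaH, THF, 0 °C; then BnBr, Bu4NI (cat.), 0 °C → rt
Reagents that add atoms: benzyl bromide BrCc1ccccc1
Why: Williamson etherification blocks the C3 oxygen, which would otherwise compete for C8a by five-membered ring closure in the key step, and the sodium alkoxide in THF at 0 °C should be alkylated much faster than it attacks the C–F carbon.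

Step 8
Reactants: 11 {(1R,2S)-2-(benzyloxy)-3-[2,4-bis(benzyloxy)-6-fluorophenyl]-1-[3,4-bis(benzyloxy)phenyl]propoxy}tri(propan-2-yl)silane
Product: 12 (1R,2S)-2-(benzyloxy)-3-[2,4-bis(benzyloxy)-6-fluorophenyl]-1-[3,4-bis(benzyloxy)phenyl]propan-1-ol
Conditions: TBAF, THF, rt
Reagents that add atoms: none
Why: Fluoride-mediated desilylation frees the benzylic C2 hydroxyl under non-acidic conditions, so the easily ionised electron-rich benzylic centre keeps its configuration.

Step 9
Reactants: 12 (1R,2S)-2-(benzyloxy)-3-[2,4-bis(benzyloxy)-6-fluorophenyl]-1-[3,4-bis(benzyloxy)phenyl]propan-1-ol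
Product: 14 (2R,3S)-3,5,7-tris(benzyloxy)-2-[3,4-bis(benzyloxy)phenyl]chromane (3,5,7,3′,4′-penta-O-benzylcatechin), via potassium alkoxide 13 (not isolated)
Conditions: KH (1.2 equiv), 18-crown-6, THF, 0 → 60 °C
Reagents that add atoms: none
Why: KH converts the C2 hydroxyl into the potassium alkoxide 13, which 18-crown-6 frees from its counter-ion; the oxygen adds to the fluorine-bearing carbon C8a to give a Meisenheimer σ-complex that loses fluoride (addition–elimination SNAr). The closest known reaction type is the intramolecular displacement of an aryl fluoride by a side-chain alkoxide to form chromans, including flavan-3-ol skeletons from 3,5-dialkoxyfluorobenzenes. Ring C closes in the 6-exo-trig mode, the C2 oxygen reaching C8a from above the plane of ring A through a six-membered transition state. No stereocentre is created: neither the C2–O nor the C3–O bond is broken, so the anti (1R,2S) arrangement set in step 4 is carried with retention into the 2,3-trans (2R,3S) pyran ring, unlike closures that pass through a C2 cation. The step needs attack by the C2 oxygen and not the C3 oxygen, which the benzyl ether on O3 secures, and substitution at C8a only, which is secured by fluorine being the single leaving group and ortho to the tether. It should work on this electron-rich ring because O5 and O7 are meta to C8a, so they cannot donate into C8a, they stabilise the σ-complex inductively, and the negative charge falls on C4a, C6 and C8, which carry no oxygen.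

Step 10
Reactants: 15 (+)-gallocatechin
Product: 16 (2R,3S)-5,7-bis(benzyloxy)-2-[3,4,5-tris(benzyloxy)phenyl]chroman-3-ol (5,7,3′,4′,5′-penta-O-benzylgallocatechin)
Conditions: BnBr (5.5 equiv), K2CO3, DMF, 0 °C → rt, Ar
Reagents that add atoms: benzyl bromide BrCc1ccccc1
Why: Williamson etherification under a weak base benzylates the five phenolic hydroxyls and leaves the much less acidic secondary 3-OH free.

Step 11
Reactants: 16 penta-O-benzylgallocatechin
Product: 18 (2R,3S,4S)-5,7-bis(benzyloxy)-4-(2-ethoxyethoxy)-2-[3,4,5-tris(benzyloxy)phenyl]chroman-3-ol, via C4 carbocation 17 (not isolated)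
Conditions: DDQ, 2-ethoxyethanol, CH2Cl2, rt
Reagents that add atoms: 2-ethoxyethanol CCOCCO
Why: DDQ benzylic oxidation removes hydride from C4, which is activated by the ortho and para oxygens of ring A, and the cation should be trapped by the alcohol on the β face, anti to the C2 aryl group, to give the 4β ether, a centre that is ionised again in steps 13 and 15.

Step 12
Reactants: 18 (2R,3S,4S)-5,7-bis(benzyloxy)-4-(2-ethoxyethoxy)-2-[3,4,5-tris(benzyloxy)phenyl]chroman-3-ol
Product: 19 (2R,3S,4S)-5,7-bis(benzyloxy)-4-(2-ethoxyethoxy)-2-[3,4,5-tris(benzyloxy)phenyl]chroman-3-yl acetate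
Conditions: Ac2O, pyridine, DMAP (cat.), CH2Cl2, rt
Reagents that add atoms: acetic anhydride CC(=O)OC(C)=O
Why: Acylation of the 3-OH installs the neighbouring group that is to direct both interflavan couplings.

Step 13
Reactants: 19 4-(2-ethoxyethoxy) acetate electrophile; 14 penta-O-benzylcatechin
Product: 21 3-O-acetyl-5,7,3′,4′,5′-penta-O-benzylgallocatechin-(4α→8)-3,5,7,3′,4′-penta-O-benzylcatechin, via acetoxy-bridged C4 carbocation 20 (not isolated)
Conditions: TMSOTf (cat.), 4 Å MS, CH2Cl2, −78 °C; 14 in excess (2 equiv, excess recovered)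
Reagents that add atoms: none
Why: Lewis acid ionisation of the C4 ether gives a cation bridged on the β face by the 3-acetoxy group, so that in this Friedel–Crafts-type alkylation C8 of 14, the most accessible nucleophilic position of its ring A, should attack from the α face and set the 3,4-trans (4α) centre, while the excess of 14 outruns self-condensation of 19.

Step 14
Reactants: 19 4-(2-ethoxyethoxy) acetate electrophile
Product: 22 (2R,3S,4S)-5,7-bis(benzyloxy)-8-bromo-4-(2-ethoxyethoxy)-2-[3,4,5-tris(benzyloxy)phenyl]chroman-3-yl acetate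
Conditions: NBS (1.0 equiv), CH2Cl2, −78 → −20 °C, dark
Reagents that add atoms: N-bromosuccinimide O=C1CCC(=O)N1Br
Why: Electrophilic aromatic bromination should take place at C8, the most nucleophilic position of the phloroglucinol-type ring A (ortho to O1 and to the 7-benzyloxy group, para to the 5-benzyloxy group), under conditions with no acid strong enough to ionise the C4 ether, and the bromine closes the position through which this electrophile would otherwise alkylate itself in the second coupling.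

Step 15
Reactants: 22 8-bromo 4-(2-ethoxyethoxy) acetate electrophile; 21 protected gallocatechin-(4α→8)-catechin dimer
Product: 24 8-bromo-3-O-acetyl-penta-O-benzylgallocatechin-(4α→8)-3-O-acetyl-penta-O-benzylgallocatechin-(4α→8)-penta-O-benzylcatechin, via 8-bromo acetoxy-bridged C4 carbocation 23 (not isolated)
Conditions: 22 (1.1 equiv), TMSOTf (cat.), 4 Å MS, CH2Cl2, −78 → −40 °C
Reagents that add atoms: none
Why: Ionisation of the C4 ether of 22 gives a cation bridged on the β face by its 3-acetoxy group that has no free C8 of its own, so in this second Friedel–Crafts-type alkylation it should be captured from the α face by C8 of the upper unit of 21, the only unsubstituted C8 position of the dimer, which sets the second 4α centre.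

Step 16
Reactants: 24 8-bromo protected trimer diacetate
Product: 25 8-bromo-penta-O-benzylgallocatechin-(4α→8)-penta-O-benzylgallocatechin-(4α→8)-3,5,7,3′,4′-penta-O-benzylcatechin (3-OH free on the upper and middle units)
Conditions: NaOMe, MeOH/THF, rt
Reagents that add atoms: none
Why: Zemplén transesterification removes both acetates under basic conditions, to which the benzyl ethers, the aryl bromide and the interflavan bonds are stable.

Step 17
Reactants: 25 8-bromo protected trimer diol
Product: 26 prodelphinidin C2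
Conditions: H2 (1 atm), Pd(OH)2/C, Et3N, THF/MeOH/H2O, rt; then dilute aqueous HCl to pH 5
Reagents that add atoms: none
Why: Hydrogenolysis cleaves all fifteen benzyl ethers and, with Et3N as acceptor of HBr, the aryl C–Br bond (hydrodehalogenation) under conditions that should leave the interflavan C–C bonds and all stereocentres untouched.

**Compound list**

1 | 1,3,5-trifluorobenzene | Fc1cc(F)cc(F)c1 | starting material
2 | 1,3-bis(benzyloxy)-5-fluorobenzene | Fc1cc(OCc2ccccc2)cc(OCc2ccccc2)c1 | intermediate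
3 | 1,5-bis(benzyloxy)-2-bromo-3-fluorobenzene | Fc1cc(OCc2ccccc2)cc(OCc2ccccc2)c1Br | intermediate
4 | 3,4-bis(benzyloxy)benzaldehyde | O=Cc1ccc(OCc2ccccc2)c(OCc2ccccc2)c1 | starting material
5 | rac-1-[3,4-bis(benzyloxy)phenyl]prop-2-en-1-ol | OC(C=C)c1ccc(OCc2ccccc2)c(OCc2ccccc2)c1 | intermediate
6 | (R)-[3,4-bis(benzyloxy)phenyl][(2S)-oxiran-2-yl]methanol | O[C@H](c1ccc(OCc2ccccc2)c(OCc2ccccc2)c1)[C@@H]1CO1 | intermediate
7 | {(R)-[3,4-bis(benzyloxy)phenyl][(2S)-oxiran-2-yl]methoxy}tri(propan-2-yl)silane | CC(C)[Si](C(C)C)(C(C)C)O[C@H](c1ccc(OCc2ccccc2)c(OCc2ccccc2)c1)[C@@H]1CO1 | intermediate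
8 | [2,4-bis(benzyloxy)-6-fluorophenyl]lithium | [Li]c1c(F)cc(OCc2ccccc2)cc1OCc1ccccc1 | intermediate
9 | (1R,2S)-3-[2,4-bis(benzyloxy)-6-fluorophenyl]-1-[3,4-bis(benzyloxy)phenyl]-1-[(triisopropylsilyl)oxy]propan-2-ol | CC(C)[Si](C(C)C)(C(C)C)O[C@H](c1ccc(OCc2ccccc2)c(OCc2ccccc2)c1)[C@@H](O)Cc1c(F)cc(OCc2ccccc2)cc1OCc1ccccc1 | intermediate
10 | sodium alkoxide of 9 | CC(C)[Si](C(C)C)(C(C)C)O[C@H](c1ccc(OCc2ccccc2)c(OCc2ccccc2)c1)[C@@H]([O-])Cc1c(F)cc(OCc2ccccc2)cc1OCc1ccccc1.[Na+] | intermediate
11 | {(1R,2S)-2-(benzyloxy)-3-[2,4-bis(benzyloxy)-6-fluorophenyl]-1-[3,4-bis(benzyloxy)phenyl]propoxy}tri(propan-2-yl)silane | CC(C)[Si](C(C)C)(C(C)C)O[C@H](c1ccc(OCc2ccccc2)c(OCc2ccccc2)c1)[C@@H](OCc1ccccc1)Cc1c(F)cc(OCc2ccccc2)cc1OCc1ccccc1 | intermediate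
12 | (1R,2S)-2-(benzyloxy)-3-[2,4-bis(benzyloxy)-6-fluorophenyl]-1-[3,4-bis(benzyloxy)phenyl]propan-1-ol | O[C@H](c1ccc(OCc2ccccc2)c(OCc2ccccc2)c1)[C@@H](OCc1ccccc1)Cc1c(F)cc(OCc2ccccc2)cc1OCc1ccccc1 | intermediate
13 | potassium alkoxide of 12 | [K+].[O-][C@H](c1ccc(OCc2ccccc2)c(OCc2ccccc2)c1)[C@@H](OCc1ccccc1)Cc1c(F)cc(OCc2ccccc2)cc1OCc1ccccc1 | intermediate
14 | (2R,3S)-3,5,7-tris(benzyloxy)-2-[3,4-bis(benzyloxy)phenyl]chromane (3,5,7,3′,4′-penta-O-benzylcatechin) | c1c(OCc3ccccc3)cc(OCc3ccccc3)c2c1O[C@H](c1ccc(OCc3ccccc3)c(OCc3ccccc3)c1)[C@@H](OCc1ccccc1)C2 | intermediate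
15 | (+)-gallocatechin, (2R,3S) | Oc1cc(O)c2c(c1)O[C@H](c1cc(O)c(O)c(O)c1)[C@@H](O)C2 | starting material
16 | (2R,3S)-5,7-bis(benzyloxy)-2-[3,4,5-tris(benzyloxy)phenyl]chroman-3-ol (penta-O-benzylgallocatechin) | c1ccccc1COc1cc(OCc3ccccc3)c2c(c1)O[C@H](c1cc(OCc3ccccc3)c(OCc3ccccc3)c(OCc3ccccc3)c1)[C@@H](O)C2 | intermediate
17 | C4 carbocation of 16 (3-hydroxy, ion pair with reduced DDQ) | c1ccccc1COc1cc(OCc3ccccc3)c2c(c1)O[C@H](c1cc(OCc3ccccc3)c(OCc3ccccc3)c(OCc3ccccc3)c1)[C@@H](O)[CH+]2 | intermediate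
18 | (2R,3S,4S)-5,7-bis(benzyloxy)-4-(2-ethoxyethoxy)-2-[3,4,5-tris(benzyloxy)phenyl]chroman-3-ol | c1ccccc1COc1cc(OCc3ccccc3)c2c(c1)O[C@H](c1cc(OCc3ccccc3)c(OCc3ccccc3)c(OCc3ccccc3)c1)[C@@H](O)[C@H]2OCCOCC | intermediate
19 | (2R,3S,4S)-5,7-bis(benzyloxy)-4-(2-ethoxyethoxy)-2-[3,4,5-tris(benzyloxy)phenyl]chroman-3-yl acetate | c1ccccc1COc1cc(OCc3ccccc3)c2c(c1)O[C@H](c1cc(OCc3ccccc3)c(OCc3ccccc3)c(OCc3ccccc3)c1)[C@@H](OC(C)=O)[C@H]2OCCOCC | intermediate
20 | C4 carbocation of the 3-acetate 19, bridged on the β face by the acetoxy group (drawn in its open form; triflate counter-ion) | c1ccccc1COc1cc(OCc3ccccc3)c2c(c1)O[C@H](c1cc(OCc3ccccc3)c(OCc3ccccc3)c(OCc3ccccc3)c1)[C@@H](OC(C)=O)[CH+]2 | intermediate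
21 | 3-O-acetyl-penta-O-benzylgallocatechin-(4α→8)-penta-O-benzylcatechin | c1ccccc1COc1cc(OCc3ccccc3)c2c(c1)O[C@H](c1cc(OCc3ccccc3)c(OCc3ccccc3)c(OCc3ccccc3)c1)[C@@H](OC(C)=O)[C@@H]2c1c(OCc3ccccc3)cc(OCc3ccccc3)c2c1O[C@H](c1ccc(OCc3ccccc3)c(OCc3ccccc3)c1)[C@@H](OCc1ccccc1)C2 | intermediate
22 | (2R,3S,4S)-5,7-bis(benzyloxy)-8-bromo-4-(2-ethoxyethoxy)-2-[3,4,5-tris(benzyloxy)phenyl]chroman-3-yl acetate | c1ccccc1COc1cc(OCc3ccccc3)c2c(c1Br)O[C@H](c1cc(OCc3ccccc3)c(OCc3ccccc3)c(OCc3ccccc3)c1)[C@@H](OC(C)=O)[C@H]2OCCOCC | intermediate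
23 | C4 carbocation of the 8-bromo 3-acetate 22, bridged on the β face by the acetoxy group (drawn in its open form; triflate counter-ion) | c1ccccc1COc1cc(OCc3ccccc3)c2c(c1Br)O[C@H](c1cc(OCc3ccccc3)c(OCc3ccccc3)c(OCc3ccccc3)c1)[C@@H](OC(C)=O)[CH+]2 | intermediate
24 | 8-bromo-3-O-acetyl-penta-O-benzylgallocatechin-(4α→8)-3-O-acetyl-penta-O-benzylgallocatechin-(4α→8)-penta-O-benzylcatechin | c1ccccc1COc1cc(OCc3ccccc3)c2c(c1Br)O[C@H](c1cc(OCc3ccccc3)c(OCc3ccccc3)c(OCc3ccccc3)c1)[C@@H](OC(C)=O)[C@@H]2c1c(OCc3ccccc3)cc(OCc3ccccc3)c2c1O[C@H](c1cc(OCc3ccccc3)c(OCc3ccccc3)c(OCc3ccccc3)c1)[C@@H](OC(C)=O)[C@@H]2c1c(OCc3ccccc3)cc(OCc3ccccc3)c2c1O[C@H](c1ccc(OCc3ccccc3)c(OCc3ccccc3)c1)[C@@H](OCc1ccccc1)C2 | intermediate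
25 | 8-bromo-penta-O-benzylgallocatechin-(4α→8)-penta-O-benzylgallocatechin-(4α→8)-penta-O-benzylcatechin (two free 3-OH) | c1ccccc1COc1cc(OCc3ccccc3)c2c(c1Br)O[C@H](c1cc(OCc3ccccc3)c(OCc3ccccc3)c(OCc3ccccc3)c1)[C@@H](O)[C@@H]2c1c(OCc3ccccc3)cc(OCc3ccccc3)c2c1O[C@H](c1cc(OCc3ccccc3)c(OCc3ccccc3)c(OCc3ccccc3)c1)[C@@H](O)[C@@H]2c1c(OCc3ccccc3)cc(OCc3ccccc3)c2c1O[C@H](c1ccc(OCc3ccccc3)c(OCc3ccccc3)c1)[C@@H](OCc1ccccc1)C2 | intermediate
26 | prodelphinidin C2, gallocatechin-(4α→8)-gallocatechin-(4α→8)-catechin | Oc1cc(O)c2c(c1)O[C@H](c1cc(O)c(O)c(O)c1)[C@@H](O)[C@@H]2c1c(O)cc(O)c2c1O[C@H](c1cc(O)c(O)c(O)c1)[C@@H](O)[C@@H]2c1c(O)cc(O)c2c1O[C@H](c1ccc(O)c(O)c1)[C@@H](O)C2 | target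

**Summary**

Total step count: 17. Longest linear sequence: 11 steps (steps 3–9, then 13, 15, 16 and 17, from aldehyde 4).

**Steps most likely to fail**

Step 9. The alkoxide may add too slowly to the electron-rich fluoroarene, so that base-induced degradation overtakes ring closure. Examples are deprotonation next to fluorine with loss of fluoride to an aryne, or attack on benzyl ethers. Fallback: the same O1–C8a bond would be closed by Pd-catalysed aryl C–O coupling (Buchwald–Hartwig-type etherification) of an aryl bromide. It sets out from epoxide 7. Purchased 1,3-bis(benzyloxy)-5-bromobenzene F1 is iodinated (NIS, cat. TFA, MeCN) para to one benzyloxy group to give 1,5-bis(benzyloxy)-3-bromo-2-iodobenzene F2. Iodine–magnesium exchange (iPrMgCl·LiCl, THF, −40 °C) gives [2,4-bis(benzyloxy)-6-bromophenyl]magnesium chloride F3, which opens 7 at its CH2 carbon under CuI catalysis to the silyl-protected bromo alcohol F4. Benzylation (NaH, BnBr) gives the benzyl ether F5, and TBAF gives the free bromo alcohol F6. Pd(OAc)2, 2-(di-tert-butylphosphino)-1,1′-binaphthyl and Cs2CO3 in toluene at 70 °C should then close ring C by oxidative addition of the C–Br bond to zerovalent palladium and C–O reductive elimination, with retention at C2 and C3. The route is rejoined at 14.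

Step 15. The hindered dimer may capture the cation too slowly, so that alkylation at the C6 positions, further alkylation of the trimer and incomplete α-facial control erode the coupling. Fallback: the chain is assembled in the opposite order, upper dimer first, by orthogonal activation of two different C4 leaving groups, so that the readily available monomer 14 serves as the nucleophile in excess. It sets out from 19 and 22. Exchange of the C4 ether of 19 for a thioether (phenylmethanethiol in excess, BF3·OEt2, CH2Cl2, −78 → −20 °C) should give (2R,3R,4R)-4-(benzylsulfanyl)-5,7-bis(benzyloxy)-2-[3,4,5-tris(benzyloxy)phenyl]chroman-3-yl acetate F7, whose C–S bond is inert to hard Lewis acids. BF3·OEt2 at −78 °C then ionises only the ether 22, and C8 of F7 (used in excess) captures the cation from the α face to give 8-bromo-3-O-acetyl-penta-O-benzylgallocatechin-(4α→8)-3-O-acetyl-4α-(benzylsulfanyl)-penta-O-benzylgallocatechin F8. AgOTf with 2,6-di-tert-butyl-4-methylpyridine (4 Å MS, CH2Cl2, −40 °C) ionises the C–S bond of F8 in the presence of an excess of 14, whose C8 attacks the acetoxy-bridged cation from the α face. The route is rejoined at 24.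

Step 4. The Ti(OiPr)4/D-(−)-DIPT catalyst may discriminate too little between the enantiomers of an aryl vinyl carbinol at useful conversion, so that the epoxy alcohol forms with eroded enantiomeric purity; half of the material is lost in any case. Fallback: resolution and epoxidation are separated. It sets out from 5. Lipase-catalysed acylation (Candida antarctica lipase B, vinyl acetate, hexane) should leave (S)-1-[3,4-bis(benzyloxy)phenyl]prop-2-en-1-ol F9 and convert its enantiomer into (R)-1-[3,4-bis(benzyloxy)phenyl]prop-2-en-1-yl acetate F10, which is separated. F9 alone is then epoxidised with stoichiometric Ti(OiPr)4, D-(−)-DIPT and t-BuOOH at −20 °C. This is now a matched, purely diastereoselective (erythro) epoxidation run to full conversion, and the route is rejoined at 6.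

**Further compounds**

F1 | step 9 | 1,3-bis(benzyloxy)-5-bromobenzene (purchased) | Brc1cc(OCc2ccccc2)cc(OCc2ccccc2)c1
F2 | step 9 | 1,5-bis(benzyloxy)-3-bromo-2-iodobenzene | Brc1cc(OCc2ccccc2)cc(OCc2ccccc2)c1I
F3 | step 9 | [2,4-bis(benzyloxy)-6-bromophenyl]magnesium chloride (not isolated) | Cl[Mg]c1c(Br)cc(OCc2ccccc2)cc1OCc1ccccc1
F4 | step 9 | (1R,2S)-3-[2,4-bis(benzyloxy)-6-bromophenyl]-1-[3,4-bis(benzyloxy)phenyl]-1-[(triisopropylsilyl)oxy]propan-2-ol | CC(C)[Si](C(C)C)(C(C)C)O[C@H](c1ccc(OCc2ccccc2)c(OCc2ccccc2)c1)[C@@H](O)Cc1c(Br)cc(OCc2ccccc2)cc1OCc1ccccc1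
F5 | step 9 | {(1R,2S)-2-(benzyloxy)-3-[2,4-bis(benzyloxy)-6-bromophenyl]-1-[3,4-bis(benzyloxy)phenyl]propoxy}tri(propan-2-yl)silane | CC(C)[Si](C(C)C)(C(C)C)O[C@H](c1ccc(OCc2ccccc2)c(OCc2ccccc2)c1)[C@@H](OCc1ccccc1)Cc1c(Br)cc(OCc2ccccc2)cc1OCc1ccccc1
F6 | step 9 | (1R,2S)-2-(benzyloxy)-3-[2,4-bis(benzyloxy)-6-bromophenyl]-1-[3,4-bis(benzyloxy)phenyl]propan-1-ol | O[C@H](c1ccc(OCc2ccccc2)c(OCc2ccccc2)c1)[C@@H](OCc1ccccc1)Cc1c(Br)cc(OCc2ccccc2)cc1OCc1ccccc1
F7 | step 15 | (2R,3R,4R)-4-(benzylsulfanyl)-5,7-bis(benzyloxy)-2-[3,4,5-tris(benzyloxy)phenyl]chroman-3-yl acetate | c1ccccc1COc1cc(OCc3ccccc3)c2c(c1)O[C@H](c1cc(OCc3ccccc3)c(OCc3ccccc3)c(OCc3ccccc3)c1)[C@@H](OC(C)=O)[C@@H]2SCc1ccccc1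
F8 | step 15 | 8-bromo-3-O-acetyl-penta-O-benzylgallocatechin-(4α→8)-3-O-acetyl-4α-(benzylsulfanyl)-penta-O-benzylgallocatechin | c1ccccc1COc1cc(OCc3ccccc3)c2c(c1Br)O[C@H](c1cc(OCc3ccccc3)c(OCc3ccccc3)c(OCc3ccccc3)c1)[C@@H](OC(C)=O)[C@@H]2c1c(OCc3ccccc3)cc(OCc3ccccc3)c2c1O[C@H](c1cc(OCc3ccccc3)c(OCc3ccccc3)c(OCc3ccccc3)c1)[C@@H](OC(C)=O)[C@@H]2SCc1ccccc1
F9 | step 4 | (S)-1-[3,4-bis(benzyloxy)phenyl]prop-2-en-1-ol | O[C@H](c1ccc(OCc2ccccc2)c(OCc2ccccc2)c1)C=C
F10 | step 4 | (R)-1-[3,4-bis(benzyloxy)phenyl]prop-2-en-1-yl acetate | CC(=O)O[C@@H](c1ccc(OCc2ccccc2)c(OCc2ccccc2)c1)C=C
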